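The whole route hangs on reading ring B (the cyclohexane of the hydrindane) as a 4‑oxygenated 2‑methylcyclohexenone. Its quaternary C7a(CH3) and the neighbouring ring‑fusion C3a(H), flanked by the CHBr carbon C7 and the carbinol carbon C4, are the α‑ and β‑carbons of that enone. One three‑component operation, copper‑mediated alkenyl addition anti to the C4 silyloxy group followed by allylation of the enolate, forms the future C3a–C3 and C7a–C1 bonds and sets the trans C3a/C7a pair. The two arms then close ring C by metathesis. The precursor is (S)‑4‑silyloxy‑2‑methylcyclohex‑2‑enone, which also supplies ring A.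

Key step: step 6

Assumption (chemistry): the lipase acetylates the R enantiomer of hydroxy enone 3 faster, as the empirical size model for secondary alcohols predicts with the alkene arm as the larger substituent; should the preference be reversed, the acetate fraction would be methanolysed and used in place of the recovered alcohol.

Remark on names: the bicyclic compounds 13–23 and 32–38 carry the locants of the target throughout (C3 bears the side chain, C3a is the ring‑fusion CH, C4 the carbinol carbon, C7 the CHBr carbon, C7a the methyl‑bearing quaternary carbon). The C3 descriptor changes between R and S with the substituent priorities, not with the geometry. Compounds 16–22 are C3 epimer mixtures and are drawn without configuration at C3.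

**Route to enone 5**

Step 1
Reactants: 1 3-ethoxy-2-methylcyclohex-2-en-1-one
Product: 2 (±)-4-ethoxy-3-methyl-2-oxocyclohex-3-en-1-yl acetate
Conditions: Mn(OAc)3·2H2O, benzene, reflux (Dean–Stark)
Reagents that add atoms: manganese triacetate CC(=O)[O-].CC(=O)[O-].CC(=O)[O-].[Mn+3]
Why: α′‑Acetoxylation of a vinylogous ester by trivalent manganese acetate proceeds through the manganese enolate, and C6 is the only enolisable α‑position because C2 is fully substituted; the product is racemic.

Step 2
Reactants: 2 (±)-4-ethoxy-3-methyl-2-oxocyclohex-3-en-1-yl acetate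
Product: 3 (±)-4-hydroxy-2-methylcyclohex-2-en-1-one
Conditions: LiAlH4, Et2O, 0 °C; then 1 M HCl, THF, 0 °C → rt
Reagents that add atoms: water O
Why: Stork–Danheiser carbonyl transposition: hydride reduces the ketone and cleaves the acetate, and acid hydrolysis of the resulting allylic enol ether unmasks the enone with the former C6 hydroxyl now at C4.

Step 3
Reactants: 3 (±)-4-hydroxy-2-methylcyclohex-2-en-1-one
Product: 4 (S)-4-hydroxy-2-methylcyclohex-2-en-1-one
Conditions: Burkholderia cepacia lipase, vinyl acetate, t-BuOMe, rt, stopped beyond half conversion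
Reagents that add atoms: none
Why: Lipase‑catalysed kinetic resolution by enantioselective transesterification: the R alcohol is expected to be acetylated, so the recovered alcohol is the S enantiomer, which fixes the only stereocentre of the precursor.

Step 4
Reactants: 4 (S)-4-hydroxy-2-methylcyclohex-2-en-1-one
Product: 5 (S)-4-(tert-butyldimethylsilyloxy)-2-methylcyclohex-2-en-1-one
Conditions: TBSCl, imidazole, CH2Cl2, rt
Reagents that add atoms: tert-butyldimethylsilyl chloride CC(C)(C)[Si](C)(C)Cl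
Why: Standard silylation of a secondary alcohol with a silyl chloride and imidazole, which leaves the stereocentre untouched.

**Alkenyl partner and key step**

Step 5
Reactants: 6 2-bromoprop-2-en-1-ol
Product: 7 2-bromoallyl 4-methoxybenzyl ether
Conditions: NaH, PMBCl, Bu4NI (cat.), THF, 0 °C → rt
Reagents that add atoms: 4-methoxybenzyl chloride COc1ccc(CCl)cc1
Why: Williamson etherification of the allylic alkoxide with the benzylic chloride; the vinylic bromide does not react.

Step 6
Reactants: 5 (S)-4-(tert-butyldimethylsilyloxy)-2-methylcyclohex-2-en-1-one + 7 2-bromoallyl 4-methoxybenzyl ether + 8 allyl bromide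
Product: 12 (2S,3S,4S)-2-allyl-4-(tert-butyldimethylsilyloxy)-3-[3-(4-methoxybenzyloxy)prop-1-en-2-yl]-2-methylcyclohexan-1-one, via alkenyllithium 9 (not isolated), via Grignard reagent 10 (not isolated), via magnesium enolate 11 (not isolated)
Conditions: 7, t-BuLi, Et2O, −78 °C; MgBr2·OEt2, −78 °C; CuBr·SMe2 (0.2 equiv), THF; 5, −78 → −40 °C; then 8, HMPA, −40 → 0 °C
Reagents that add atoms: none
Why: Catalytic monovalent copper turns Grignard reagent 10 into an alkenylcuprate that adds to C3 of enone 5 (π‑complexation, oxidative addition, reductive elimination) and leaves the regiodefined, tetrasubstituted magnesium enolate 11, which is then C‑allylated by SN2 attack on allyl bromide. The closest known reaction type is the copper‑mediated conjugate addition of alkenyl Grignard reagents to 2‑methylcycloalkenones with alkylation of the enolate in the same flask, the three‑component pattern also used on 4‑silyloxycyclopentenones. No ring is closed; the new C3–alkenyl and C2–allyl bonds are the future C3a–C3 and C7a–C1 bonds of ring C. C3 is controlled by the C4 stereocentre, the cuprate entering axially on the face opposite the silyloxy group; C2 is controlled by C3, allyl bromide approaching the enolate face opposite the new alkenyl group, so that allyl and alkenyl end trans. The step needs 1,4‑ over 1,2‑addition (secured by copper), alkylation at the enolate carbon that is formed (no proton source, so the enolate cannot move to C6) and C‑ over O‑allylation (soft allylic bromide, HMPA).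

**Ring C, the ring B bromide and the side‑chain aldehyde**

Step 7
Reactants: 12 (2S,3S,4S)-2-allyl-4-(tert-butyldimethylsilyloxy)-3-[3-(4-methoxybenzyloxy)prop-1-en-2-yl]-2-methylcyclohexan-1-one
Product: 13 (3aS,4S,7aS)-4-(tert-butyldimethylsilyloxy)-3-[(4-methoxybenzyloxy)methyl]-7a-methyl-1,3a,4,5,6,7a-hexahydro-7H-inden-7-one
Conditions: second-generation Grubbs catalyst (5 mol%), CH2Cl2, 40 °C
Reagents that add atoms: none
Why: Ring‑closing metathesis between the allyl group and the 1,1‑disubstituted alkene closes the cyclopentene (ring C) with loss of ethene, and the trans arrangement of the two arms from step 6 becomes the trans ring fusion.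

Step 8
Reactants: 13 (3aS,4S,7aS)-4-(tert-butyldimethylsilyloxy)-3-[(4-methoxybenzyloxy)methyl]-7a-methyl-1,3a,4,5,6,7a-hexahydro-7H-inden-7-one
Product: 14 (3aS,4S,7aS)-4-(tert-butyldimethylsilyloxy)-3-[(4-methoxybenzyloxy)methyl]-7a-methyl-3a,4,5,7a-tetrahydro-1H-inden-7-yl trifluoromethanesulfonate
Conditions: KN(SiMe3)2, PhNTf2, THF, −78 → 0 °C
Reagents that add atoms: N-phenylbis(trifluoromethanesulfonimide) O=S(=O)(N(c1ccccc1)S(=O)(=O)C(F)(F)F)C(F)(F)F
Why: Enol triflate formation: deprotonation can only occur at C6 because C7a is quaternary, and the potassium enolate is O‑sulfonylated by PhNTf2.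

Step 9
Reactants: 14 (3aS,4S,7aS)-4-(tert-butyldimethylsilyloxy)-3-[(4-methoxybenzyloxy)methyl]-7a-methyl-3a,4,5,7a-tetrahydro-1H-inden-7-yl trifluoromethanesulfonate
Product: 15 (3aS,4S,7aS)-7-bromo-4-(tert-butyldimethylsilyloxy)-3-[(4-methoxybenzyloxy)methyl]-7a-methyl-3a,4,5,7a-tetrahydro-1H-indene
Conditions: Ni(cod)2 (10 mol%), LiBr, DMA/THF, rt
Reagents that add atoms: lithium bromide [Li+].[Br-]
Why: Nickel‑catalysed halogen exchange of an enol triflate (oxidative addition of zerovalent nickel into the C–O bond, triflate–bromide exchange, reductive elimination) gives the alkenyl bromide under neutral conditions that spare both ethers.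

Step 10
Reactants: 15 (3aS,4S,7aS)-7-bromo-4-(tert-butyldimethylsilyloxy)-3-[(4-methoxybenzyloxy)methyl]-7a-methyl-3a,4,5,7a-tetrahydro-1H-indene
Product: 16 (3aS,4S,7S,7aS)-7-bromo-4-(tert-butyldimethylsilyloxy)-3-[(4-methoxybenzyloxy)methyl]-7a-methyloctahydro-1H-indene (C3 epimers)
Conditions: Mn(dpm)3 (10 mol%), PhSiH3, t-BuOOH, i-PrOH, rt
Reagents that add atoms: none
Why: Hydrogen‑atom‑transfer hydrogenation, which turns alkenyl halides into alkyl halides without cleaving the C–Br bond, reduces both alkenes: the α‑bromo radical at C7 takes up hydrogen axially on the face opposite the axial C7a methyl, which places bromine equatorial (7S), while the C3 radical can be quenched from either face, so that C3 epimers are expected and are converged in step 16.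

Step 11
Reactants: 16 (3aS,4S,7S,7aS)-7-bromo-4-(tert-butyldimethylsilyloxy)-3-[(4-methoxybenzyloxy)methyl]-7a-methyloctahydro-1H-indene (C3 epimers)
Product: 17 (3aS,4S,7S,7aS)-7-bromo-3-[(4-methoxybenzyloxy)methyl]-7a-methyloctahydro-1H-inden-4-ol (C3 epimers)
Conditions: HF·pyridine, THF/pyridine, 0 °C → rt
Reagents that add atoms: none
Why: Fluoride‑mediated cleavage of the secondary silyl ether; the PMB ether and the equatorial, neopentyl‑type bromide are inert to HF·pyridine.

Step 12
Reactants: 17 (3aS,4S,7S,7aS)-7-bromo-3-[(4-methoxybenzyloxy)methyl]-7a-methyloctahydro-1H-inden-4-ol (C3 epimers)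
Product: 18 (3aS,7S,7aS)-7-bromo-3-[(4-methoxybenzyloxy)methyl]-7a-methyloctahydro-4H-inden-4-one (C3 epimers)
Conditions: Dess–Martin periodinane, NaHCO3, CH2Cl2, 0 °C → rt
Reagents that add atoms: none
Why: Dess–Martin oxidation of the secondary alcohol under buffered, base‑free conditions, chosen so that the ring‑fusion hydrogen at C3a next to the new ketone is not epimerised.

Step 13
Reactants: 18 (3aS,7S,7aS)-7-bromo-3-[(4-methoxybenzyloxy)methyl]-7a-methyloctahydro-4H-inden-4-one (C3 epimers)
Product: 19 (3aS,4R,7S,7aS)-7-bromo-3-[(4-methoxybenzyloxy)methyl]-4,7a-dimethyloctahydro-1H-inden-4-ol (C3 epimers)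
Conditions: MeLi, CeCl3, THF, −78 °C
Reagents that add atoms: methyllithium (delivered as MeCeCl2) [Li]C
Why: 1,2‑Addition of the weakly basic organocerium reagent to the enolisable ketone: axial attack is blocked by the syn‑axial C7a methyl, so methyl enters equatorially and the hydroxyl becomes axial (4R).

Step 14
Reactants: 19 (3aS,4R,7S,7aS)-7-bromo-3-[(4-methoxybenzyloxy)methyl]-4,7a-dimethyloctahydro-1H-inden-4-ol (C3 epimers)
Product: 20 (3aS,4R,7S,7aS)-7-bromo-3-[(4-methoxybenzyloxy)methyl]-4,7a-dimethyl-4-(triethylsilyloxy)octahydro-1H-indene (C3 epimers)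
Conditions: Et3SiOTf, 2,6-lutidine, CH2Cl2, −78 → 0 °C
Reagents that add atoms: triethylsilyl trifluoromethanesulfonate CC[Si](CC)(CC)OS(=O)(=O)C(F)(F)F
Why: Silylation of the hindered tertiary alcohol with a silyl triflate; the silyl ether prevents lactol formation with the C3 side chain and makes the cis arrangement of side chain and oxygen strongly unfavourable in step 16.

Step 15
Reactants: 20 (3aS,4R,7S,7aS)-7-bromo-3-[(4-methoxybenzyloxy)methyl]-4,7a-dimethyl-4-(triethylsilyloxy)octahydro-1H-indene (C3 epimers)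
Product: 21 [(3aS,4R,7S,7aS)-7-bromo-4,7a-dimethyl-4-(triethylsilyloxy)octahydro-1H-inden-3-yl]methanol (C3 epimers)
Conditions: DDQ, CH2Cl2/pH 7 buffer, 0 °C
Reagents that add atoms: none
Why: Oxidative cleavage of the PMB ether by DDQ (benzylic hydride abstraction, hydrolysis of the oxocarbenium ion), which leaves the silyl ether and the bromide intact.

Step 16
Reactants: 21 [(3aS,4R,7S,7aS)-7-bromo-4,7a-dimethyl-4-(triethylsilyloxy)octahydro-1H-inden-3-yl]methanol (C3 epimers)
Product: 23 (3R,3aS,4R,7S,7aS)-7-bromo-4,7a-dimethyl-4-(triethylsilyloxy)octahydro-1H-indene-3-carbaldehyde, via aldehyde epimer mixture 22 (not isolated)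
Conditions: Dess–Martin periodinane, NaHCO3, CH2Cl2, 0 °C; then DBU, CH2Cl2, rt
Reagents that add atoms: none
Why: Dess–Martin oxidation to the aldehyde followed by base‑mediated epimerisation through the enolate: the aldehyde cis to the axial C4 silyloxy group and to the angular methyl is far more strained, so both C3 epimers should converge on the 3R aldehyde, in which the formyl group is trans to both.

**Ring A fragment (from a second portion of 5)**

Step 17
Reactants: 5 (S)-4-(tert-butyldimethylsilyloxy)-2-methylcyclohex-2-en-1-one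
Product: 25 (S)-4-(tert-butyldimethylsilyloxy)-2,2-dimethylcyclohexan-1-one, via lithium enolate 24 (not isolated)
Conditions: LiBH(s-Bu)3, THF, −78 °C; then MeI, HMPA, −78 → 0 °C
Reagents that add atoms: iodomethane CI
Why: Conjugate reduction–enolate alkylation: the hindered borohydride adds hydride to the unsubstituted β‑carbon and the regiodefined lithium enolate is methylated at C2, which becomes the gem‑dimethyl carbon; the C4 stereocentre is not touched.

Step 18
Reactants: 25 (S)-4-(tert-butyldimethylsilyloxy)-2,2-dimethylcyclohexan-1-one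
Product: 26 (S)-4-(tert-butyldimethylsilyloxy)-6,6-dimethylcyclohex-1-en-1-yl trifluoromethanesulfonate
Conditions: KN(SiMe3)2, PhNTf2, THF, −78 → 0 °C
Reagents that add atoms: N-phenylbis(trifluoromethanesulfonimide) O=S(=O)(N(c1ccccc1)S(=O)(=O)C(F)(F)F)C(F)(F)F
Why: Enol triflate formation: enolisation is possible only away from the quaternary carbon, and the potassium enolate is O‑sulfonylated by PhNTf2.

Step 19
Reactants: 26 (S)-4-(tert-butyldimethylsilyloxy)-6,6-dimethylcyclohex-1-en-1-yl trifluoromethanesulfonate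
Product: 27 (S)-[(4-bromo-5,5-dimethylcyclohex-3-en-1-yl)oxy](tert-butyl)dimethylsilane
Conditions: Ni(cod)2 (10 mol%), LiBr, DMA/THF, rt
Reagents that add atoms: lithium bromide [Li+].[Br-]
Why: The same nickel‑catalysed triflate‑to‑bromide exchange as in step 9, here on a simpler enol triflate.

Step 20
Reactants: 27 (S)-[(4-bromo-5,5-dimethylcyclohex-3-en-1-yl)oxy](tert-butyl)dimethylsilane
Product: 28 {[(1S,4S)-4-bromo-3,3-dimethylcyclohexyl]oxy}(tert-butyl)dimethylsilane
Conditions: Mn(dpm)3 (10 mol%), PhSiH3, t-BuOOH, i-PrOH, rt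
Reagents that add atoms: none
Why: Hydrogen‑atom‑transfer hydrogenation of the alkenyl bromide: the chair is held by the silyloxy group, which stays equatorial to avoid a syn‑axial methyl, and the α‑bromo radical takes up hydrogen axially, anti to the neighbouring axial methyl, so that bromine ends equatorial and trans to oxygen (4S).

Step 21
Reactants: 28 {[(1S,4S)-4-bromo-3,3-dimethylcyclohexyl]oxy}(tert-butyl)dimethylsilane
Product: 29 (1S,4S)-4-bromo-3,3-dimethylcyclohexan-1-ol
Conditions: HF·pyridine, THF, 0 °C → rt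
Reagents that add atoms: none
Why: Fluoride‑mediated desilylation of a secondary silyl ether; the secondary neopentyl‑type bromide is not displaced.

Step 22
Reactants: 29 (1S,4S)-4-bromo-3,3-dimethylcyclohexan-1-ol
Product: 30 (S)-4-bromo-3,3-dimethylcyclohexan-1-one
Conditions: Dess–Martin periodinane, NaHCO3, CH2Cl2, 0 °C → rt
Reagents that add atoms: none
Why: Dess–Martin oxidation removes the auxiliary carbinol stereocentre after it has relayed its configuration to the CHBr carbon.

Step 23
Reactants: 30 (S)-4-bromo-3,3-dimethylcyclohexan-1-one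
Product: 31 (S)-4-bromo-5,5-dimethylcyclohex-1-en-1-yl trifluoromethanesulfonate
Conditions: KN(SiMe3)2, PhNTf2, THF, −78 °C
Reagents that add atoms: N-phenylbis(trifluoromethanesulfonimide) O=S(=O)(N(c1ccccc1)S(=O)(=O)C(F)(F)F)C(F)(F)F
Why: Kinetic enol triflate formation: deprotonation of the 3,3‑dimethylcyclohexanone takes place on the CH2CH2CHBr side, away from the neopentyl methylene, and the enolate is trapped at −78 °C before it can displace the γ‑bromide.

**Coupling and end game**

Step 24
Reactants: 23 (3R,3aS,4R,7S,7aS)-7-bromo-4,7a-dimethyl-4-(triethylsilyloxy)octahydro-1H-indene-3-carbaldehyde + 31 (S)-4-bromo-5,5-dimethylcyclohex-1-en-1-yl trifluoromethanesulfonate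
Product: 32 [(S)-4-bromo-5,5-dimethylcyclohex-1-en-1-yl][(3R,3aS,4R,7S,7aS)-7-bromo-4,7a-dimethyl-4-(triethylsilyloxy)octahydro-1H-inden-3-yl]methanol (carbinol epimers)
Conditions: CrCl2, NiCl2 (cat.), DMF, rt
Reagents that add atoms: none
Why: Nozaki–Hiyama–Kishi coupling: nickel‑catalysed formation of the alkenylchromium reagent from the triflate and its non‑basic addition to the α‑branched aldehyde, which tolerates both secondary bromides; the new carbinol centre is removed in step 25.

Step 25
Reactants: 32 [(S)-4-bromo-5,5-dimethylcyclohex-1-en-1-yl][(3R,3aS,4R,7S,7aS)-7-bromo-4,7a-dimethyl-4-(triethylsilyloxy)octahydro-1H-inden-3-yl]methanol (carbinol epimers)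
Product: 33 [(S)-4-bromo-5,5-dimethylcyclohex-1-en-1-yl][(3R,3aS,4R,7S,7aS)-7-bromo-4,7a-dimethyl-4-(triethylsilyloxy)octahydro-1H-inden-3-yl]methanone
Conditions: Dess–Martin periodinane, NaHCO3, CH2Cl2, 0 °C → rt
Reagents that add atoms: none
Why: Dess–Martin oxidation of the allylic alcohol mixture to a single cyclohexenyl ketone; C3 stays in its thermodynamically preferred configuration.

Step 26
Reactants: 33 [(S)-4-bromo-5,5-dimethylcyclohex-1-en-1-yl][(3R,3aS,4R,7S,7aS)-7-bromo-4,7a-dimethyl-4-(triethylsilyloxy)octahydro-1H-inden-3-yl]methanone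
Product: 34 N'-tosylhydrazone of ketone 33
Conditions: TsNHNH2, PPTS (cat.), EtOH/THF, 60 °C
Reagents that add atoms: 4-methylbenzenesulfonohydrazide Cc1ccc(cc1)S(=O)(=O)NN
Why: Acid‑catalysed condensation of the enone with tosylhydrazide gives the α,β‑unsaturated tosylhydrazone needed for reductive transposition.

Step 27
Reactants: 34 N'-tosylhydrazone of ketone 33
Product: 37 (3S,3aS,4R,7S,7aS)-7-bromo-3-{(E)-[(4S)-4-bromo-3,3-dimethylcyclohexylidene]methyl}-4,7a-dimethyl-4-(triethylsilyloxy)octahydro-1H-indene, via tosylhydrazine 35 (not isolated), via allylic diazene 36 (not isolated)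
Conditions: catecholborane, CHCl3, 0 °C → rt; then NaOAc·3H2O, 60 °C
Reagents that add atoms: none
Why: Reductive 1,3‑transposition of an α,β‑unsaturated tosylhydrazone: catecholborane reduces the C=N bond, acetate triggers loss of sulfinate, and the allylic diazene loses N2 in a retro‑ene step that delivers hydrogen to the ring A alkene CH and moves the double bond to the exocyclic position; in the transition state the hydrindanyl group should sit over the ring alkene (only a vinylic hydrogen there) and not beside the neopentyl methylene, which places it cis to the CH2CH2CHBr arm and gives the E alkene.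

Step 28
Reactants: 37 (3S,3aS,4R,7S,7aS)-7-bromo-3-{(E)-[(4S)-4-bromo-3,3-dimethylcyclohexylidene]methyl}-4,7a-dimethyl-4-(triethylsilyloxy)octahydro-1H-indene
Product: 38 (3S,3aS,4R,7S,7aS)-7-bromo-3-{(E)-[(4S)-4-bromo-3,3-dimethylcyclohexylidene]methyl}-4,7a-dimethyloctahydro-1H-inden-4-ol
Conditions: HF·pyridine, THF, 0 °C → rt
Reagents that add atoms: none
Why: Fluoride cleavage of the tertiary triethylsilyl ether under mildly acidic conditions that should neither ionise the tertiary alcohol nor isomerise the alkene.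

**Compound list**

1 | 3-ethoxy-2-methylcyclohex-2-en-1-one | CCOC1=C(C)C(=O)CCC1 | starting material
2 | (±)-4-ethoxy-3-methyl-2-oxocyclohex-3-en-1-yl acetate | CCOC1=C(C)C(=O)C(OC(C)=O)CC1 | intermediate
3 | (±)-4-hydroxy-2-methylcyclohex-2-en-1-one | CC1=CC(O)CCC1=O | intermediate
4 | (S)-4-hydroxy-2-methylcyclohex-2-en-1-one | CC1=C[C@@H](O)CCC1=O | intermediate
5 | (S)-4-(tert-butyldimethylsilyloxy)-2-methylcyclohex-2-en-1-one | CC1=C[C@@H](O[Si](C)(C)C(C)(C)C)CCC1=O | intermediate
6 | 2-bromoprop-2-en-1-ol | C=C(Br)CO | starting material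
7 | 2-bromoallyl 4-methoxybenzyl ether | C=C(Br)COCc1ccc(OC)cc1 | intermediate
8 | allyl bromide | C=CCBr | starting material
9 | {3-[(4-methoxybenzyl)oxy]prop-1-en-2-yl}lithium | [Li]C(=C)COCc1ccc(OC)cc1 | intermediate
10 | {3-[(4-methoxybenzyl)oxy]prop-1-en-2-yl}magnesium bromide | C=C([Mg]Br)COCc1ccc(OC)cc1 | intermediate
11 | bromomagnesium (3S,4S)-4-(tert-butyldimethylsilyloxy)-3-[3-(4-methoxybenzyloxy)prop-1-en-2-yl]-2-methylcyclohex-1-en-1-olate | CC1=C(O[Mg]Br)CC[C@H](O[Si](C)(C)C(C)(C)C)[C@H]1C(=C)COCc1ccc(OC)cc1 | intermediate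
12 | (2S,3S,4S)-2-allyl-4-(tert-butyldimethylsilyloxy)-3-[3-(4-methoxybenzyloxy)prop-1-en-2-yl]-2-methylcyclohexan-1-one | C=CC[C@]1(C)C(=O)CC[C@H](O[Si](C)(C)C(C)(C)C)[C@H]1C(=C)COCc2ccc(OC)cc2 | intermediate
13 | (3aS,4S,7aS)-4-(tert-butyldimethylsilyloxy)-3-[(4-methoxybenzyloxy)methyl]-7a-methyl-1,3a,4,5,6,7a-hexahydro-7H-inden-7-one | COc1ccc(COCC2=CC[C@]3(C)C(=O)CC[C@H](O[Si](C)(C)C(C)(C)C)[C@@H]23)cc1 | intermediate
14 | (3aS,4S,7aS)-4-(tert-butyldimethylsilyloxy)-3-[(4-methoxybenzyloxy)methyl]-7a-methyl-3a,4,5,7a-tetrahydro-1H-inden-7-yl trifluoromethanesulfonate | COc1ccc(COCC2=CC[C@]3(C)C(OS(=O)(=O)C(F)(F)F)=CC[C@H](O[Si](C)(C)C(C)(C)C)[C@@H]23)cc1 | intermediate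
15 | (3aS,4S,7aS)-7-bromo-4-(tert-butyldimethylsilyloxy)-3-[(4-methoxybenzyloxy)methyl]-7a-methyl-3a,4,5,7a-tetrahydro-1H-indene | COc1ccc(COCC2=CC[C@]3(C)C(Br)=CC[C@H](O[Si](C)(C)C(C)(C)C)[C@@H]23)cc1 | intermediate
16 | (3aS,4S,7S,7aS)-7-bromo-4-(tert-butyldimethylsilyloxy)-3-[(4-methoxybenzyloxy)methyl]-7a-methyloctahydro-1H-indene (C3 epimers) | COc1ccc(COCC2CC[C@]3(C)[C@@H](Br)CC[C@H](O[Si](C)(C)C(C)(C)C)[C@@H]23)cc1 | intermediate
17 | (3aS,4S,7S,7aS)-7-bromo-3-[(4-methoxybenzyloxy)methyl]-7a-methyloctahydro-1H-inden-4-ol (C3 epimers) | COc1ccc(COCC2CC[C@]3(C)[C@@H](Br)CC[C@H](O)[C@@H]23)cc1 | intermediate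
18 | (3aS,7S,7aS)-7-bromo-3-[(4-methoxybenzyloxy)methyl]-7a-methyloctahydro-4H-inden-4-one (C3 epimers) | COc1ccc(COCC2CC[C@]3(C)[C@@H](Br)CCC(=O)[C@@H]23)cc1 | intermediate
19 | (3aS,4R,7S,7aS)-7-bromo-3-[(4-methoxybenzyloxy)methyl]-4,7a-dimethyloctahydro-1H-inden-4-ol (C3 epimers) | COc1ccc(COCC2CC[C@]3(C)[C@@H](Br)CC[C@@](C)(O)[C@@H]23)cc1 | intermediate
20 | (3aS,4R,7S,7aS)-7-bromo-3-[(4-methoxybenzyloxy)methyl]-4,7a-dimethyl-4-(triethylsilyloxy)octahydro-1H-indene (C3 epimers) | COc1ccc(COCC2CC[C@]3(C)[C@@H](Br)CC[C@@](C)(O[Si](CC)(CC)CC)[C@@H]23)cc1 | intermediate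
21 | [(3aS,4R,7S,7aS)-7-bromo-4,7a-dimethyl-4-(triethylsilyloxy)octahydro-1H-inden-3-yl]methanol (C3 epimers) | OCC1CC[C@]2(C)[C@@H](Br)CC[C@@](C)(O[Si](CC)(CC)CC)[C@@H]12 | intermediate
22 | (3aS,4R,7S,7aS)-7-bromo-4,7a-dimethyl-4-(triethylsilyloxy)octahydro-1H-indene-3-carbaldehyde (C3 epimers) | O=CC1CC[C@]2(C)[C@@H](Br)CC[C@@](C)(O[Si](CC)(CC)CC)[C@@H]12 | intermediate
23 | (3R,3aS,4R,7S,7aS)-7-bromo-4,7a-dimethyl-4-(triethylsilyloxy)octahydro-1H-indene-3-carbaldehyde | O=C[C@@H]1CC[C@]2(C)[C@@H](Br)CC[C@@](C)(O[Si](CC)(CC)CC)[C@@H]12 | intermediate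
24 | lithium (S)-4-(tert-butyldimethylsilyloxy)-2-methylcyclohex-1-en-1-olate | CC1=C(O[Li])CC[C@H](O[Si](C)(C)C(C)(C)C)C1 | intermediate
25 | (S)-4-(tert-butyldimethylsilyloxy)-2,2-dimethylcyclohexan-1-one | CC1(C)C[C@@H](O[Si](C)(C)C(C)(C)C)CCC1=O | intermediate
26 | (S)-4-(tert-butyldimethylsilyloxy)-6,6-dimethylcyclohex-1-en-1-yl trifluoromethanesulfonate | CC1(C)C[C@@H](O[Si](C)(C)C(C)(C)C)CC=C1OS(=O)(=O)C(F)(F)F | intermediate
27 | (S)-[(4-bromo-5,5-dimethylcyclohex-3-en-1-yl)oxy](tert-butyl)dimethylsilane | CC1(C)C[C@@H](O[Si](C)(C)C(C)(C)C)CC=C1Br | intermediate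
28 | {[(1S,4S)-4-bromo-3,3-dimethylcyclohexyl]oxy}(tert-butyl)dimethylsilane | CC1(C)C[C@@H](O[Si](C)(C)C(C)(C)C)CC[C@@H]1Br | intermediate
29 | (1S,4S)-4-bromo-3,3-dimethylcyclohexan-1-ol | CC1(C)C[C@@H](O)CC[C@@H]1Br | intermediate
30 | (S)-4-bromo-3,3-dimethylcyclohexan-1-one | CC1(C)CC(=O)CC[C@@H]1Br | intermediate
31 | (S)-4-bromo-5,5-dimethylcyclohex-1-en-1-yl trifluoromethanesulfonate | CC1(C)CC(OS(=O)(=O)C(F)(F)F)=CC[C@@H]1Br | intermediate
32 | [(S)-4-bromo-5,5-dimethylcyclohex-1-en-1-yl][(3R,3aS,4R,7S,7aS)-7-bromo-4,7a-dimethyl-4-(triethylsilyloxy)octahydro-1H-inden-3-yl]methanol (carbinol epimers) | OC([C@@H]1CC[C@]2(C)[C@@H](Br)CC[C@@](C)(O[Si](CC)(CC)CC)[C@@H]12)C1=CC[C@H](Br)C(C)(C)C1 | intermediate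
33 | [(S)-4-bromo-5,5-dimethylcyclohex-1-en-1-yl][(3R,3aS,4R,7S,7aS)-7-bromo-4,7a-dimethyl-4-(triethylsilyloxy)octahydro-1H-inden-3-yl]methanone | O=C([C@@H]1CC[C@]2(C)[C@@H](Br)CC[C@@](C)(O[Si](CC)(CC)CC)[C@@H]12)C1=CC[C@H](Br)C(C)(C)C1 | intermediate
34 | N'-tosylhydrazone of ketone 33 (C=N geometry open) | Cc1ccc(cc1)S(=O)(=O)NN=C([C@@H]1CC[C@]2(C)[C@@H](Br)CC[C@@](C)(O[Si](CC)(CC)CC)[C@@H]12)C1=CC[C@H](Br)C(C)(C)C1 | intermediate
35 | N'-alkyl tosylhydrazide from hydride addition to 34 (carbinyl epimers; boron-bound in the flask) | Cc1ccc(cc1)S(=O)(=O)NNC([C@@H]1CC[C@]2(C)[C@@H](Br)CC[C@@](C)(O[Si](CC)(CC)CC)[C@@H]12)C1=CC[C@H](Br)C(C)(C)C1 | intermediate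
36 | allylic diazene from 35 (carbinyl epimers) | N=NC([C@@H]1CC[C@]2(C)[C@@H](Br)CC[C@@](C)(O[Si](CC)(CC)CC)[C@@H]12)C1=CC[C@H](Br)C(C)(C)C1 | intermediate
37 | (3S,3aS,4R,7S,7aS)-7-bromo-3-{(E)-[(4S)-4-bromo-3,3-dimethylcyclohexylidene]methyl}-4,7a-dimethyl-4-(triethylsilyloxy)octahydro-1H-indene | CC1(C)C/C(=C/[C@@H]2CC[C@]3(C)[C@@H](Br)CC[C@@](C)(O[Si](CC)(CC)CC)[C@@H]23)CC[C@@H]1Br | intermediate
38 | (3S,3aS,4R,7S,7aS)-7-bromo-3-{(E)-[(4S)-4-bromo-3,3-dimethylcyclohexylidene]methyl}-4,7a-dimethyloctahydro-1H-inden-4-ol | CC1(C)C/C(=C/[C@@H]2CC[C@]3(C)[C@@H](Br)CC[C@@](C)(O)[C@@H]23)CC[C@@H]1Br | target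

**Step count and risks**

Total step count: 28. Longest linear sequence: 20 steps (steps 1–4, 6–16 and 24–28); the ring A branch (steps 17–23) starts from the same enone 5.

The three steps most likely to fail:

1. Step 27. The retro‑ene step may pass through the other rotamer and give the Z alkene or an E/Z mixture; hydride may also add in a conjugate sense. Fallback: the alkene is made by carbonyl olefination instead of transposition. Aldehyde 23 is reduced (NaBH4, MeOH) to [(3R,3aS,4R,7S,7aS)-7-bromo-4,7a-dimethyl-4-(triethylsilyloxy)octahydro-1H-inden-3-yl]methanol F1, which is converted (I2, PPh3, imidazole) into (3R,3aS,4R,7S,7aS)-7-bromo-3-(iodomethyl)-4,7a-dimethyl-4-(triethylsilyloxy)octahydro-1H-indene F2 and heated with PPh3 in MeCN to the triphenylphosphonium iodide F3. Its ylide (NaN(SiMe3)2, THF, −78 °C) is condensed with ketone 30 in a Wittig reaction, which should give 37 together with its Z isomer F4; the isomers are to be separated on AgNO3‑impregnated silica. The fallback sets out from 23 and 30 and rejoins the route at 37.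

2. Step 23. The enolate of the γ‑bromo ketone may close a cyclopropane by 1,3‑elimination of bromide before it is triflated, or may form on the wrong side. Fallback: no enolate is generated. Ketone 30 is condensed with hydrazine to (S)-(4-bromo-3,3-dimethylcyclohexylidene)hydrazine F5 and oxidised with I2 and tetramethylguanidine (Barton vinyl iodide synthesis) to (S)-4-bromo-1-iodo-5,5-dimethylcyclohex-1-ene F6, which replaces triflate 31 in the Nozaki–Hiyama–Kishi coupling of step 24. The fallback sets out from 30 and rejoins the route at 32.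

3. Step 6. C‑Allylation of the hindered, tetrasubstituted magnesium enolate may be outrun by proton transfer or O‑allylation, which would cost the quaternary centre. Fallback: the enolate 11 formed from 5 and 10 is captured on oxygen with allyl chloroformate as allyl (3S,4S)-4-(tert-butyldimethylsilyloxy)-3-[3-(4-methoxybenzyloxy)prop-1-en-2-yl]-2-methylcyclohex-1-en-1-yl carbonate F7. The allyl group is then moved to carbon by decarboxylative Tsuji allylation (Pd(PPh3)4, THF, rt), again on the face opposite the C3 alkenyl group. The fallback sets out from 5 and rejoins the route at 12.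

Further compounds

F1 | step 27 | [(3R,3aS,4R,7S,7aS)-7-bromo-4,7a-dimethyl-4-(triethylsilyloxy)octahydro-1H-inden-3-yl]methanol | OC[C@@H]1CC[C@]2(C)[C@@H](Br)CC[C@@](C)(O[Si](CC)(CC)CC)[C@@H]12
F2 | step 27 | (3R,3aS,4R,7S,7aS)-7-bromo-3-(iodomethyl)-4,7a-dimethyl-4-(triethylsilyloxy)octahydro-1H-indene | IC[C@@H]1CC[C@]2(C)[C@@H](Br)CC[C@@](C)(O[Si](CC)(CC)CC)[C@@H]12
F3 | step 27 | {[(3R,3aS,4R,7S,7aS)-7-bromo-4,7a-dimethyl-4-(triethylsilyloxy)octahydro-1H-inden-3-yl]methyl}triphenylphosphonium iodide | [I-].c1ccc(cc1)[P+](C[C@@H]1CC[C@]2(C)[C@@H](Br)CC[C@@](C)(O[Si](CC)(CC)CC)[C@@H]12)(c1ccccc1)c1ccccc1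
F4 | step 27 | (3S,3aS,4R,7S,7aS)-7-bromo-3-{(Z)-[(4S)-4-bromo-3,3-dimethylcyclohexylidene]methyl}-4,7a-dimethyl-4-(triethylsilyloxy)octahydro-1H-indene | CC1(C)C/C(=C\[C@@H]2CC[C@]3(C)[C@@H](Br)CC[C@@](C)(O[Si](CC)(CC)CC)[C@@H]23)CC[C@@H]1Br
F5 | step 23 | (S)-(4-bromo-3,3-dimethylcyclohexylidene)hydrazine | CC1(C)CC(=NN)CC[C@@H]1Br
F6 | step 23 | (S)-4-bromo-1-iodo-5,5-dimethylcyclohex-1-ene | CC1(C)CC(I)=CC[C@@H]1Br
F7 | step 6 | allyl (3S,4S)-4-(tert-butyldimethylsilyloxy)-3-[3-(4-methoxybenzyloxy)prop-1-en-2-yl]-2-methylcyclohex-1-en-1-yl carbonate | CC1=C(OC(=O)OCC=C)CC[C@H](O[Si](C)(C)C(C)(C)C)[C@H]1C(=C)COCc1ccc(OC)cc1
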